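## Analysis of the target

Cathayanon H (18) is a dihydroflavonol, that is a chroman-4-one. Ring A (C4a to C8a) carries hydroxyls at C5 and C7, ring C carries the aryl group at C2 and a hydroxyl at C3, and ring B is a 4-hydroxyphenyl group flanked by two 3-methylbut-2-enyl (prenyl) chains. The only stereocentres are C2 and C3. Both are R, and the aryl and hydroxyl groups are trans (both equatorial), which is also the more stable relative configuration. Three parts are sensitive:

- The two trisubstituted alkenes ortho to a phenol cyclise to chromans with acid and react first with electrophilic oxidants, boranes and hydrogenation catalysts.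
- The benzylic C2–O1 ether is para to the 4'-oxygen, so a phenoxide there opens ring C through a quinone methide and scrambles C2.
- The α-hydroxy ketone is enolisable at C3 and is dehydrogenated to the flavonol by base and air.

The difficulty is therefore twofold: the anti C2/C3 diad must be set in absolute terms by an oxidant that ignores the prenyl groups, and ring C must be closed and four hydroxyls unmasked without strong acid or base. The strategy rests on ring A. In the open-chain aryl ether it is a 3,5-dioxygenated phenoxy group, symmetric about the axis through the O1-bearing carbon (the future C8a) and the carbon para to it. The two carbons ortho to O1 (the future C4a and C8) are therefore interchangeable, and each is ortho or para to all three ring oxygens. An acyl carbon at C4, tethered through C3 and C2 to O1, can reach only these two carbons, and either one gives the same chromanone.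

## Retrosynthetic reasoning

Locants C2, C3, C4, C4a, C8a and O1 refer to the chromanone. In the open-chain compounds, propanoate C3 is the future C2 and propanoate C2 is the future C3.

**18 from 17 (four O–Si bonds).** All four hydroxyls are masked as silyl ethers: triisopropylsilyl on the three phenols and tert-butyldimethylsilyl on O3. Silyl ethers are removed by buffered fluoride, which needs neither acid, base nor hydrogen. On ring A the silyloxy groups also keep the ring a strong π-nucleophile for the ring closure.

**17 from 15 through 16 (C4–C4a bond).** This is the only C–C bond between ring C and ring A. Cutting it leaves ring A as a symmetric nucleophile and puts both stereocentres into an acyclic acid, where they can be set beforehand. The forward reaction is an intramolecular acylation by acid chloride 16. It must leave no base near the C3 proton (no ketene), must not ionise the benzylic C2–O1 bond, and must keep the acid it releases away from the prenyl alkenes. A free acylium ion is avoided, because an α-oxygenated one tends to decarbonylate. Activation is by hydrogen bonding in a fluorinated alcohol, with a hindered pyridine as proton trap.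

**15 from 14 from 13 (ester unmasking and O3 silylation).** The carboxyl group is carried as an allyl ester and released by zerovalent palladium. Saponification would strip the aryl silyl ethers and invite β-elimination of the aryloxide. The secondary hydroxyl is silylated before the acid is freed, so that the acid chloride has no competing nucleophile.

**13 from 10 and 12 (benzylic C–O bond, the future C2–O1).** The phenoxide of 12 opens the trans epoxide 10 at its benzylic carbon with inversion. This joins rings A and B convergently and turns the trans epoxide into the anti diad stereospecifically. The aryl silyl groups are triisopropylsilyl because smaller silyl groups migrate between phenoxide oxygens under such conditions. The forward reaction must alkylate on oxygen rather than on ring carbon, must attack the benzylic carbon, and must proceed with clean inversion.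

**12 from 11 (two O–Si bonds).** Ring A comes from the symmetric triol 11 by twofold silylation.

**10 from 8 through 9 (the two C–O bonds of the epoxide).** A nucleophilic, catalyst-controlled epoxidation of the unsaturated acyl imidazole 8 sets both stereocentres. A peroxide anion selects the one electron-poor alkene. Electrophilic epoxidation or dihydroxylation would go to the prenyl groups first. The acyl imidazole passes through perester 9, which lets the ester group be chosen in the same flask.

**8 from 6, and 6 from 4 and 5 (acyl–N bond; aryl–Cβ bond).** The cinnamic acid 6 is assembled from aryl iodide 4 and acrylic acid 5 by a Mizoroki–Heck reaction, which fixes the E geometry.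

**4 from 3, and 3 from 1 and 2 (O–Si bond; two aryl–CH2 bonds).** Both prenyl groups are introduced by ortho C-alkylation of the sodium phenoxide of 1 with 2 in a non-polar solvent. Iodine blocks the para position and then serves as the handle for the Heck reaction. A phenol with a para carbonyl group would give a less nucleophilic phenoxide and would need a separate two-carbon homologation.

## Alternatives that were turned down

**Alternative 1:**
- Disconnection: O1–C2 and C3–C4 of ring C. This splits the target into a ring A carbonyl component, 2-hydroxy-4,6-bis(methoxymethoxy)benzaldehyde A2, and a ring B alkene, the (E)-styrylboronate A3.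
- Forward key step: an orthoformate and a chiral phosphoric acid turn A2 into an ortho-quinone methide with a methoxy group on its exocyclic carbon. This heterodiene adds A3 in an inverse-demand [4+2] cycloaddition to give the 2,3-trans 4-methoxy-3-borylchroman A1. Oxidation of the C–B bond, oxidation at C4 and removal of the acetals would follow.
- For it: it is the most convergent of the four plans. Two ring bonds and both stereocentres form in one catalytic step, and the polarity is right: the boron-bearing carbon is the nucleophilic one and the aryl-bearing carbon ends on O1.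
- Against it: C4 arrives as a benzylic methyl ether at the alcohol oxidation level. The ketone then needs a benzylic oxidation on a chroman with two prenyl groups and an electron-rich phenol. The cycloaddition runs under Brønsted acid with the free 2,6-diprenylphenol of A3, the combination that closes chromans. Face selectivity would have to come from an ion pair of the phosphate with a quinone methide and a vinylboronate partner, for which the control elements are not established. The methoxymethyl ethers need acid at the end.
- Comparison: it would be shorter and is stronger on convergence. The chosen route offers instead C4 at the ketone level from the start, stereocentres from two reactions of well-understood course, and a fluoride-only deprotection.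

**Alternative 2:**
- Disconnection: O1–C8a and C4–C4a. Ring A enters as a two-carbon aryne unit, and the whole C2–C3–C4 chain comes with ring B as the anti hydroxy ester A5.
- Forward key step: fluoride releases the aryne from the ortho-silyl aryl triflate A6. The benzylic alkoxide of A5 adds to the aryne carbon meta to the neighbouring alkoxy group. The aryl anion, now ortho to that alkoxy group, attacks the ester and gives chromanone A4.
- For it: two bonds and ring C form in one operation without acid, so the prenyl groups are safer in the ring-closing step than in the chosen route. The regiochemistry of addition to a 3-alkoxyaryne is the one required.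
- Against it: the nucleophile is the alkoxide of a β-hydroxy ester with an electron-rich aryl group. It can revert by retro-aldol cleavage, and its α-carbon can epimerise under basic fluoride. The aryl anion is more likely to take a proton from a second molecule of A5 than to acylate, which stops at the open aryl ether. A6 needs several steps from 11. A4 carries four methoxymethyl groups, whose removal needs acid next to prenyl groups and a free phenol.
- Comparison: it is stronger in bonds formed per step and in the mildness of the ring closure. The chosen route separates the two bond formations, so the C–O bond comes from a stereospecific epoxide opening and the C–C bond from an acylation with no alkoxide present, and it ends without acid.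

**Alternative 3:**
- Disconnection: C3–C4, with C4 as an acyl anion equivalent and C3 as an aldehyde. Ring C is closed from the acylsilane aldehyde A8, in which O1 already links ring A to C2.
- Forward key step: a chiral lithium phosphite adds to the acylsilane, and a Brook rearrangement moves the negative charge to C4. This carbanion adds to the aldehyde. Silyl transfer to the new alkoxide with loss of the phosphite gives the 3-silyloxy ketone A7. C2 of A8 is α to the aldehyde and benzylic, so it racemises, and the catalyst has to convert one enantiomer selectively while it sets C3.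
- For it: the closure is catalytic and redox-neutral. It sets both stereocentres in the ring-forming step and delivers C4 as the ketone with O3 already silylated. No asymmetric epoxidation is needed, and on that point it is stronger than the chosen route.
- Against it: one catalyst must control the resolution at C2, the new centre at C3 and their trans relationship at once, in an intramolecular setting where the tether dictates much of the geometry. The α-aryl-α-aryloxy aldehyde is enolisable enough to condense with itself under the basic catalyst. The acylsilane, wedged between two oxygen substituents on ring A, and the aldehyde each need several steps, so A8 is long to make. The acetals again need acid at the end.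
- Comparison: the chosen route is more conservative. Its stereocentres come from an established catalytic epoxidation and an inversion, and its uncertain step creates no stereocentre.

Key step: step 10

Assumption: the (S)-configured ligand in step 5 is taken to deliver the 2R,3S epoxide, by analogy with the facial preference of this catalyst family toward β-aryl enones. The sense is checked on the first run, and the antipodal ligand is used if it proves opposite.

## Route

Step 1
Reactants: 1 4-iodophenol; 2 1-bromo-3-methylbut-2-ene (prenyl bromide)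
Product: 3 4-iodo-2,6-bis(3-methylbut-2-enyl)phenol
Conditions: NaH (2.2 equiv), toluene, 0 °C; 2 (2.2 equiv), rt
Reagents that add atoms: none
Why: In toluene the sodium phenoxide reacts as a tight aggregate whose oxygen is shielded, so the ortho carbons attack the primary carbon of 2 (SN2, linear prenyl kept) and the dienone tautomerises back to the phenol; iodine blocks the para position, and a second deprotonation and alkylation should fill the other ortho position (ortho C-alkylation of a phenoxide in a non-polar medium).

Step 2
Reactants: 3 4-iodo-2,6-bis(3-methylbut-2-enyl)phenol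
Product: 4 [4-iodo-2,6-bis(3-methylbut-2-enyl)phenoxy]triisopropylsilane
Conditions: i-Pr3SiOTf (1.3 equiv), 2,6-lutidine (2 equiv), CH2Cl2, 0 °C to rt
Reagents that add atoms: triisopropylsilyl trifluoromethanesulfonate, CC(C)[Si](C(C)C)(C(C)C)OS(=O)(=O)C(F)(F)F
Why: A silyl triflate with a hindered pyridine silylates even a 2,6-dialkylphenol (O-silylation); the bulky group, twisted out of the ring plane by the two prenyl groups, should survive the basic and nucleophilic steps that follow and tempers the donor strength of the oxygen toward the benzylic position.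

Step 3
Reactants: 4 [4-iodo-2,6-bis(3-methylbut-2-enyl)phenoxy]triisopropylsilane; 5 prop-2-enoic acid (acrylic acid)
Product: 6 (E)-3-[3,5-bis(3-methylbut-2-enyl)-4-(triisopropylsilyloxy)phenyl]prop-2-enoic acid
Conditions: Pd(OAc)2 (5 mol %), P(o-tol)3 (10 mol %), Et3N (3 equiv), DMF, 90 °C
Reagents that add atoms: none
Why: Mizoroki–Heck reaction: zerovalent palladium inserts into the C–I bond, the aryl group adds to the unsubstituted terminus of 5 and syn β-hydride elimination should give the E acid; the trisubstituted prenyl alkenes do not insert, and the hindered aryl silyl ether tolerates triethylamine.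

Step 4
Reactants: 6 (E)-3-[3,5-bis(3-methylbut-2-enyl)-4-(triisopropylsilyloxy)phenyl]prop-2-enoic acid
Product: 8 (E)-3-[3,5-bis(3-methylbut-2-enyl)-4-(triisopropylsilyloxy)phenyl]-1-(4-phenylimidazol-1-yl)prop-2-en-1-one, via mixed pivalic anhydride 7 (not isolated)
Conditions: t-BuCOCl (1.1 equiv), Et3N (2.2 equiv), THF, −20 °C; 4-phenyl-1H-imidazole (1.2 equiv), −20 °C to rt
Reagents that add atoms: 4-phenyl-1H-imidazole, c1ccc(-c2c[nH]cn2)cc1
Why: Acyl substitution through a mixed pivalic anhydride, which the imidazole attacks at the less hindered cinnamoyl carbonyl and through its less hindered nitrogen; no hydrogen chloride is set free, so the prenyl groups are not at risk.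

Step 5
Reactants: 8 (E)-3-[3,5-bis(3-methylbut-2-enyl)-4-(triisopropylsilyloxy)phenyl]-1-(4-phenylimidazol-1-yl)prop-2-en-1-one
Product: 10 prop-2-enyl (2R,3S)-3-[3,5-bis(3-methylbut-2-enyl)-4-(triisopropylsilyloxy)phenyl]oxirane-2-carboxylate (trans), via epoxy tert-butyl perester 9 (not isolated)
Conditions: La(O-i-Pr)3 (10 mol %), (S)-BINOL (10 mol %), Ph3AsO (10 mol %), t-BuOOH (2.4 equiv), 4 Å molecular sieves, THF, rt; then CH2=CHCH2OH (20 equiv), rt
Reagents that add atoms: tert-butyl hydroperoxide, CC(C)(C)OO; prop-2-en-1-ol, C=CCO
Why: Catalytic asymmetric nucleophilic epoxidation (Weitz–Scheffer type) of an unsaturated acyl imidazole: the lanthanum peroxide adds tert-butylperoxide to the β-carbon of the acyl donor held in the BINOL pocket and the enolate closes on oxygen to the trans epoxide, the ligand fixing the face and with it C2 (R) and C3 (S). In the same flask the imidazolide is exchanged to perester 9, which allyl alcohol should convert into the ester. Because the oxidant is a nucleophile, only the electron-poor alkene reacts and the prenyl alkenes are left alone.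

Step 6
Reactants: 11 benzene-1,3,5-triol (phloroglucinol)
Product: 12 3,5-bis(triisopropylsilyloxy)phenol
Conditions: i-Pr3SiCl (2.0 equiv), imidazole (4 equiv), DMF, 0 °C to rt; chromatography, mono- and tris-ethers recycled
Reagents that add atoms: chlorotriisopropylsilane, CC(C)[Si](Cl)(C(C)C)C(C)C
Why: Statistical O-silylation of a threefold-symmetric triol with two equivalents of a bulky silyl chloride; silicon is a hard electrophile and goes to oxygen and not to ring carbon, and the over- and under-silylated fractions can be returned to the process.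

Step 7
Reactants: 10 prop-2-enyl (2R,3S)-3-[3,5-bis(3-methylbut-2-enyl)-4-(triisopropylsilyloxy)phenyl]oxirane-2-carboxylate; 12 3,5-bis(triisopropylsilyloxy)phenol
Product: 13 prop-2-enyl (2R,3R)-3-[3,5-bis(triisopropylsilyloxy)phenoxy]-2-hydroxy-3-[3,5-bis(3-methylbut-2-enyl)-4-(triisopropylsilyloxy)phenyl]propanoate
Conditions: 12 (1.5 equiv), t-BuOK (0.2 equiv), DMF, rt; then 10, 40 °C
Reagents that add atoms: none
Why: The phenoxide of 12, present in catalytic amount and regenerated by proton transfer from the product alkoxide, should open the trans epoxide by SN2 attack at the benzylic carbon anti to the leaving oxygen (phenoxide opening of a 3-arylglycidate); this inverts propanoate C3 (the future C2, now R) and leaves C2 (the future C3, R) untouched, which gives the anti diad that becomes 2,3-trans in ring C. A polar aprotic solvent favours O- over C-alkylation, and triisopropylsilyl groups resist transfer between phenoxide oxygens.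

Step 8
Reactants: 13 prop-2-enyl (2R,3R)-3-[3,5-bis(triisopropylsilyloxy)phenoxy]-2-hydroxy-3-[3,5-bis(3-methylbut-2-enyl)-4-(triisopropylsilyloxy)phenyl]propanoate
Product: 14 prop-2-enyl (2R,3R)-3-[3,5-bis(triisopropylsilyloxy)phenoxy]-2-(tert-butyldimethylsilyloxy)-3-[3,5-bis(3-methylbut-2-enyl)-4-(triisopropylsilyloxy)phenyl]propanoate
Conditions: t-BuMe2SiOTf (1.5 equiv), 2,6-lutidine (3 equiv), CH2Cl2, −40 to 0 °C
Reagents that add atoms: tert-butyldimethylsilyl trifluoromethanesulfonate, CC(C)(C)[Si](C)(C)OS(=O)(=O)C(F)(F)F
Why: O-silylation of the hindered secondary hydroxyl with a silyl triflate; 2,6-lutidine is too weak to enolise the ester, so C2 should not epimerise and the β-aryloxy group should not be eliminated.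

Step 9
Reactants: 14 prop-2-enyl (2R,3R)-3-[3,5-bis(triisopropylsilyloxy)phenoxy]-2-(tert-butyldimethylsilyloxy)-3-[3,5-bis(3-methylbut-2-enyl)-4-(triisopropylsilyloxy)phenyl]propanoate
Product: 15 (2R,3R)-3-[3,5-bis(triisopropylsilyloxy)phenoxy]-2-(tert-butyldimethylsilyloxy)-3-[3,5-bis(3-methylbut-2-enyl)-4-(triisopropylsilyloxy)phenyl]propanoic acid
Conditions: Pd(PPh3)4 (5 mol %), morpholine (5 equiv), THF, rt; aqueous citric acid work-up (pH 4)
Reagents that add atoms: none
Why: Palladium-catalysed deallylation: zerovalent palladium ionises the allyl ester to a π-allylpalladium carboxylate and morpholine takes up the allyl group. The conditions are neutral, so the aryl silyl ethers (which hydroxide would cleave) and the C2 configuration should survive, and the prenyl groups, which carry no leaving group, are inert.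

Step 10
Reactants: 15 (2R,3R)-3-[3,5-bis(triisopropylsilyloxy)phenoxy]-2-(tert-butyldimethylsilyloxy)-3-[3,5-bis(3-methylbut-2-enyl)-4-(triisopropylsilyloxy)phenyl]propanoic acid
Product: 17 (2R,3R)-3-(tert-butyldimethylsilyloxy)-2-[3,5-bis(3-methylbut-2-enyl)-4-(triisopropylsilyloxy)phenyl]-5,7-bis(triisopropylsilyloxy)chroman-4-one, via acid chloride 16 (not isolated)
Conditions: 1-chloro-N,N,2-trimethylprop-1-en-1-amine (1.1 equiv), CH2Cl2, 0 °C to rt; then 2,6-di-tert-butyl-4-methylpyridine (1.5 equiv), (CF3)2CHOH/CH2Cl2 1:4, 0.01 M, −20 to 0 °C
Reagents that add atoms: none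
Why: The α-chloroenamine converts the acid into acid chloride 16 and takes up the carboxyl oxygen as an amide without releasing hydrogen chloride, so the C3 proton meets neither acid nor base at this stage. In the fluorinated alcohol the carbonyl oxygen and the chlorine of 16 are hydrogen-bonded, and a ring A carbon ortho to O1 (ortho to one silyloxy group, para to the other) attacks the acyl carbon to give an arenium ion that loses chloride and gives its proton to the hindered pyridine; this is an intramolecular Friedel–Crafts acylation of a 3-aryloxypropanoyl chloride, the standard access to chroman-4-ones. Ring C should close in a 6-exo-trig mode at the acyl carbon (6-exo-dig if an ion pair is reached), with the arene π-bond as the endocyclic nucleophile. No stereocentre is formed; C2 and C3 are carried through, and the step has only to leave them alone. Site selectivity comes from the substrate: the two carbons ortho to O1 are interchanged by rotation about the O1–aryl bond and give the same product, the carbon between the two silyloxy groups cannot reach the acyl carbon, and the ring B carbons that would close an indanone have no oxygen ortho or para to them. Retention at C3 rests on the absence of a base able to form the ketene (the pyridine is too hindered and too weak), and retention at C2 on the buffer, the low temperature and the twisted, weakly donating 4'-silyloxy group, which keep the benzylic ether from ionising. A free α-silyloxy acylium ion would tend to lose carbon monoxide, which is why activation is by hydrogen bonding and not by a strong Lewis acid. The aryl ketone deactivates ring A against a second acylation, and loss of the peri 5-O-silyl group, should it occur, is harmless because step 11 removes it anyway.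

Step 11
Reactants: 17 (2R,3R)-3-(tert-butyldimethylsilyloxy)-2-[3,5-bis(3-methylbut-2-enyl)-4-(triisopropylsilyloxy)phenyl]-5,7-bis(triisopropylsilyloxy)chroman-4-one
Product: 18 cathayanon H, (2R,3R)-3,5,7-trihydroxy-2-[4-hydroxy-3,5-bis(3-methylbut-2-enyl)phenyl]chroman-4-one
Conditions: Bu4NF (6 equiv), AcOH (6 equiv), THF, 0 °C to rt, under argon
Reagents that add atoms: none
Why: Global desilylation: fluoride attacks silicon at the three aryl silyl ethers and the secondary silyl ether, and acetic acid protonates each aryloxide or alkoxide as it is released. No phenoxide should build up that could open ring C through the para-quinone methide, epimerise C2 or let air dehydrogenate the ring, and no strong acid is present that could cyclise a prenyl group onto the 4'-hydroxyl.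

## Compound list

1 | 4-iodophenol | Oc1ccc(I)cc1 | starting material
2 | 1-bromo-3-methylbut-2-ene (prenyl bromide) | CC(C)=CCBr | starting material
3 | 4-iodo-2,6-bis(3-methylbut-2-enyl)phenol | CC(C)=CCc1cc(I)cc(CC=C(C)C)c1O | intermediate
4 | [4-iodo-2,6-bis(3-methylbut-2-enyl)phenoxy]triisopropylsilane | CC(C)=CCc1cc(I)cc(CC=C(C)C)c1O[Si](C(C)C)(C(C)C)C(C)C | intermediate
5 | prop-2-enoic acid (acrylic acid) | C=CC(=O)O | starting material
6 | (E)-3-[3,5-bis(3-methylbut-2-enyl)-4-(triisopropylsilyloxy)phenyl]prop-2-enoic acid | CC(C)=CCc1cc(/C=C/C(=O)O)cc(CC=C(C)C)c1O[Si](C(C)C)(C(C)C)C(C)C | intermediate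
7 | (E)-3-[3,5-bis(3-methylbut-2-enyl)-4-(triisopropylsilyloxy)phenyl]prop-2-enoic 2,2-dimethylpropanoic anhydride | CC(C)=CCc1cc(/C=C/C(=O)OC(=O)C(C)(C)C)cc(CC=C(C)C)c1O[Si](C(C)C)(C(C)C)C(C)C | intermediate (not isolated)
8 | (E)-3-[3,5-bis(3-methylbut-2-enyl)-4-(triisopropylsilyloxy)phenyl]-1-(4-phenylimidazol-1-yl)prop-2-en-1-one | CC(C)=CCc1cc(/C=C/C(=O)n2cnc(-c3ccccc3)c2)cc(CC=C(C)C)c1O[Si](C(C)C)(C(C)C)C(C)C | intermediate
9 | tert-butyl (2R,3S)-3-[3,5-bis(3-methylbut-2-enyl)-4-(triisopropylsilyloxy)phenyl]oxirane-2-carboperoxoate | CC(C)=CCc1cc([C@@H]2O[C@H]2C(=O)OOC(C)(C)C)cc(CC=C(C)C)c1O[Si](C(C)C)(C(C)C)C(C)C | intermediate (not isolated)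
10 | prop-2-enyl (2R,3S)-3-[3,5-bis(3-methylbut-2-enyl)-4-(triisopropylsilyloxy)phenyl]oxirane-2-carboxylate | CC(C)=CCc1cc([C@@H]2O[C@H]2C(=O)OCC=C)cc(CC=C(C)C)c1O[Si](C(C)C)(C(C)C)C(C)C | intermediate
11 | benzene-1,3,5-triol (phloroglucinol) | Oc1cc(O)cc(O)c1 | starting material
12 | 3,5-bis(triisopropylsilyloxy)phenol | Oc1cc(O[Si](C(C)C)(C(C)C)C(C)C)cc(O[Si](C(C)C)(C(C)C)C(C)C)c1 | intermediate
13 | prop-2-enyl (2R,3R)-3-[3,5-bis(triisopropylsilyloxy)phenoxy]-2-hydroxy-3-[3,5-bis(3-methylbut-2-enyl)-4-(triisopropylsilyloxy)phenyl]propanoate | CC(C)=CCc1cc([C@@H](Oc2cc(O[Si](C(C)C)(C(C)C)C(C)C)cc(O[Si](C(C)C)(C(C)C)C(C)C)c2)[C@@H](O)C(=O)OCC=C)cc(CC=C(C)C)c1O[Si](C(C)C)(C(C)C)C(C)C | intermediate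
14 | prop-2-enyl (2R,3R)-3-[3,5-bis(triisopropylsilyloxy)phenoxy]-2-(tert-butyldimethylsilyloxy)-3-[3,5-bis(3-methylbut-2-enyl)-4-(triisopropylsilyloxy)phenyl]propanoate | CC(C)=CCc1cc([C@@H](Oc2cc(O[Si](C(C)C)(C(C)C)C(C)C)cc(O[Si](C(C)C)(C(C)C)C(C)C)c2)[C@@H](O[Si](C)(C)C(C)(C)C)C(=O)OCC=C)cc(CC=C(C)C)c1O[Si](C(C)C)(C(C)C)C(C)C | intermediate
15 | (2R,3R)-3-[3,5-bis(triisopropylsilyloxy)phenoxy]-2-(tert-butyldimethylsilyloxy)-3-[3,5-bis(3-methylbut-2-enyl)-4-(triisopropylsilyloxy)phenyl]propanoic acid | CC(C)=CCc1cc([C@@H](Oc2cc(O[Si](C(C)C)(C(C)C)C(C)C)cc(O[Si](C(C)C)(C(C)C)C(C)C)c2)[C@@H](O[Si](C)(C)C(C)(C)C)C(=O)O)cc(CC=C(C)C)c1O[Si](C(C)C)(C(C)C)C(C)C | intermediate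
16 | (2R,3R)-3-[3,5-bis(triisopropylsilyloxy)phenoxy]-2-(tert-butyldimethylsilyloxy)-3-[3,5-bis(3-methylbut-2-enyl)-4-(triisopropylsilyloxy)phenyl]propanoyl chloride | CC(C)=CCc1cc([C@@H](Oc2cc(O[Si](C(C)C)(C(C)C)C(C)C)cc(O[Si](C(C)C)(C(C)C)C(C)C)c2)[C@@H](O[Si](C)(C)C(C)(C)C)C(=O)Cl)cc(CC=C(C)C)c1O[Si](C(C)C)(C(C)C)C(C)C | intermediate (not isolated)
17 | (2R,3R)-3-(tert-butyldimethylsilyloxy)-2-[3,5-bis(3-methylbut-2-enyl)-4-(triisopropylsilyloxy)phenyl]-5,7-bis(triisopropylsilyloxy)chroman-4-one | CC(C)=CCc1cc([C@H]2Oc3cc(O[Si](C(C)C)(C(C)C)C(C)C)cc(O[Si](C(C)C)(C(C)C)C(C)C)c3C(=O)[C@@H]2O[Si](C)(C)C(C)(C)C)cc(CC=C(C)C)c1O[Si](C(C)C)(C(C)C)C(C)C | intermediate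
18 | cathayanon H, (2R,3R)-3,5,7-trihydroxy-2-[4-hydroxy-3,5-bis(3-methylbut-2-enyl)phenyl]chroman-4-one | CC(C)=CCc1cc([C@H]2Oc3cc(O)cc(O)c3C(=O)[C@@H]2O)cc(CC=C(C)C)c1O | target

## Step count and least certain steps

Total step count: 11. Longest linear sequence: 10 steps (steps 1 to 5 and 7 to 11). Step 6 is a one-step side branch.

**Step 10 (key step).**
- What may go wrong: addition of the released hydrogen chloride to the prenyl alkenes, or acid-promoted ionisation of the benzylic C–O bond with loss of the C2 configuration, if the buffer is not effective; decarbonylation of the activated acyl group, which the α-oxygen favours; capture of the acid chloride by the fluorinated alcohol before the ring attacks.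
- Fallback: the C4–C4a bond is made by an aryl anion instead of through an arenium ion (Parham cyclisation). It sets out from 11 and 10 and returns at 17. Compound 11 is mono-iodinated (I2, NaHCO3, THF/H2O, 0 °C; all three ring carbons are equivalent) to 2-iodobenzene-1,3,5-triol F1. F1 is silylated twice (i-Pr3SiCl, imidazole, DMF; the unhindered hydroxyl para to iodine first, then one of the two equivalent flanking ones) to 2-iodo-3,5-bis(triisopropylsilyloxy)phenol F2. F2 takes the place of 12 under the conditions of step 7 and opens 10 to prop-2-enyl (2R,3R)-2-hydroxy-3-[2-iodo-3,5-bis(triisopropylsilyloxy)phenoxy]-3-[3,5-bis(3-methylbut-2-enyl)-4-(triisopropylsilyloxy)phenyl]propanoate F3. Silylation as in step 8 gives prop-2-enyl (2R,3R)-2-(tert-butyldimethylsilyloxy)-3-[2-iodo-3,5-bis(triisopropylsilyloxy)phenoxy]-3-[3,5-bis(3-methylbut-2-enyl)-4-(triisopropylsilyloxy)phenyl]propanoate F4. Iodine–magnesium exchange on F4 (i-PrMgCl·LiCl, 1.05 equiv, THF, −40 °C) should give an arylmagnesium species ortho to O1 that adds to the allyl ester within the same molecule and, after loss of the allyl oxide, gives 17 without acid and without an acid chloride.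

**Step 7.**
- What may go wrong: alkylation of the ambident phenoxide on ring carbon instead of oxygen; slow transfer of silyl groups between phenoxide oxygens; partial ionisation at the benzylic carbon with erosion of the anti relationship; competing attack at the carbon α to the ester.
- Fallback: the epoxide is opened as an epoxy alcohol under titanium assistance, with no free phenoxide. It sets out from 10 and returns at 15. NaBH4 (MeOH/THF, 0 °C) reduces the glycidic ester to [(2S,3S)-3-[3,5-bis(3-methylbut-2-enyl)-4-(triisopropylsilyloxy)phenyl]oxiran-2-yl]methanol F5. Ti(O-i-Pr)4 (1.5 equiv) and 12 in CH2Cl2 at rt deliver the phenol to C3 of the titanium-bound epoxy alcohol with inversion. This should give (2S,3R)-3-[3,5-bis(triisopropylsilyloxy)phenoxy]-3-[3,5-bis(3-methylbut-2-enyl)-4-(triisopropylsilyloxy)phenyl]propane-1,2-diol F6. Twofold silylation (t-BuMe2SiOTf, 2,6-lutidine) gives the 1,2-bis(tert-butyldimethylsilyl) ether F7. Selective cleavage of the primary silyl ether (HF·pyridine, pyridine/THF, 0 °C) gives (2S,3R)-3-[3,5-bis(triisopropylsilyloxy)phenoxy]-2-(tert-butyldimethylsilyloxy)-3-[3,5-bis(3-methylbut-2-enyl)-4-(triisopropylsilyloxy)phenyl]propan-1-ol F8. Parikh–Doering oxidation (SO3·pyridine, DMSO, i-Pr2NEt, CH2Cl2, 0 °C) gives the (2R,3R) aldehyde F9. Pinnick oxidation (NaClO2, NaH2PO4, 2-methylbut-2-ene in large excess to protect the prenyl groups and ring A, t-BuOH/H2O) gives 15.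

**Step 5.**
- What may go wrong: slow conjugate addition of the peroxide to an acceptor deactivated by its electron-rich aryl group; insufficient facial selectivity; hydrolysis of the acyl imidazole; ring opening of the electron-rich epoxide on purification.
- Fallback: the alkene is oxidised through a directing hydroxyl instead of as a Michael acceptor. It sets out from 8 and returns at 15. NaBH4 (THF/H2O, 0 °C) reduces the acyl imidazole to (E)-3-[3,5-bis(3-methylbut-2-enyl)-4-(triisopropylsilyloxy)phenyl]prop-2-en-1-ol F10. Sharpless asymmetric epoxidation (Ti(O-i-Pr)4, L-(+)-diethyl tartrate, t-BuOOH, 4 Å molecular sieves, CH2Cl2, −20 °C) oxidises only the alkene held to titanium through the allylic hydroxyl. It should give the (2S,3S) epoxy alcohol F5, which is carried on to 15 exactly as in the fallback for step 7.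

**Step 1.**
- What may go wrong: O-alkylation competing with C-alkylation; a stop at the mono-prenyl stage; attack through the tertiary end of the allyl system; acid-induced closure of a prenyl group onto the phenol during work-up.
- Fallback: the prenyl groups are put in by cross-coupling at defined carbons. It sets out from 1 and returns at 6. Compound 1 is brominated at both ortho positions (Br2, AcOH, rt) to 2,6-dibromo-4-iodophenol F11 and silylated as in step 2 to (2,6-dibromo-4-iodophenoxy)triisopropylsilane F12. A Mizoroki–Heck reaction with 5 under the conditions of step 3 at 70 °C engages only the C–I bond and gives (E)-3-[3,5-dibromo-4-(triisopropylsilyloxy)phenyl]prop-2-enoic acid F13. A twofold Stille coupling with tributyl(3-methylbut-2-enyl)stannane (Pd(PPh3)4, DMF, 100 °C) should then give 6.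

## Further compounds

F1 | step 10 | 2-iodobenzene-1,3,5-triol | Oc1cc(O)c(I)c(O)c1
F2 | step 10 | 2-iodo-3,5-bis(triisopropylsilyloxy)phenol | Oc1cc(O[Si](C(C)C)(C(C)C)C(C)C)cc(O[Si](C(C)C)(C(C)C)C(C)C)c1I
F3 | step 10 | prop-2-enyl (2R,3R)-2-hydroxy-3-[2-iodo-3,5-bis(triisopropylsilyloxy)phenoxy]-3-[3,5-bis(3-methylbut-2-enyl)-4-(triisopropylsilyloxy)phenyl]propanoate | CC(C)=CCc1cc([C@@H](Oc2cc(O[Si](C(C)C)(C(C)C)C(C)C)cc(O[Si](C(C)C)(C(C)C)C(C)C)c2I)[C@@H](O)C(=O)OCC=C)cc(CC=C(C)C)c1O[Si](C(C)C)(C(C)C)C(C)C
F4 | step 10 | prop-2-enyl (2R,3R)-2-(tert-butyldimethylsilyloxy)-3-[2-iodo-3,5-bis(triisopropylsilyloxy)phenoxy]-3-[3,5-bis(3-methylbut-2-enyl)-4-(triisopropylsilyloxy)phenyl]propanoate | CC(C)=CCc1cc([C@@H](Oc2cc(O[Si](C(C)C)(C(C)C)C(C)C)cc(O[Si](C(C)C)(C(C)C)C(C)C)c2I)[C@@H](O[Si](C)(C)C(C)(C)C)C(=O)OCC=C)cc(CC=C(C)C)c1O[Si](C(C)C)(C(C)C)C(C)C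
F5 | step 7 | [(2S,3S)-3-[3,5-bis(3-methylbut-2-enyl)-4-(triisopropylsilyloxy)phenyl]oxiran-2-yl]methanol | CC(C)=CCc1cc([C@@H]2O[C@H]2CO)cc(CC=C(C)C)c1O[Si](C(C)C)(C(C)C)C(C)C
F6 | step 7 | (2S,3R)-3-[3,5-bis(triisopropylsilyloxy)phenoxy]-3-[3,5-bis(3-methylbut-2-enyl)-4-(triisopropylsilyloxy)phenyl]propane-1,2-diol | CC(C)=CCc1cc([C@@H](Oc2cc(O[Si](C(C)C)(C(C)C)C(C)C)cc(O[Si](C(C)C)(C(C)C)C(C)C)c2)[C@@H](O)CO)cc(CC=C(C)C)c1O[Si](C(C)C)(C(C)C)C(C)C
F7 | step 7 | (2S,3R)-1,2-bis(tert-butyldimethylsilyloxy)-3-[3,5-bis(triisopropylsilyloxy)phenoxy]-3-[3,5-bis(3-methylbut-2-enyl)-4-(triisopropylsilyloxy)phenyl]propane | CC(C)=CCc1cc([C@@H](Oc2cc(O[Si](C(C)C)(C(C)C)C(C)C)cc(O[Si](C(C)C)(C(C)C)C(C)C)c2)[C@@H](O[Si](C)(C)C(C)(C)C)CO[Si](C)(C)C(C)(C)C)cc(CC=C(C)C)c1O[Si](C(C)C)(C(C)C)C(C)C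
F8 | step 7 | (2S,3R)-3-[3,5-bis(triisopropylsilyloxy)phenoxy]-2-(tert-butyldimethylsilyloxy)-3-[3,5-bis(3-methylbut-2-enyl)-4-(triisopropylsilyloxy)phenyl]propan-1-ol | CC(C)=CCc1cc([C@@H](Oc2cc(O[Si](C(C)C)(C(C)C)C(C)C)cc(O[Si](C(C)C)(C(C)C)C(C)C)c2)[C@@H](O[Si](C)(C)C(C)(C)C)CO)cc(CC=C(C)C)c1O[Si](C(C)C)(C(C)C)C(C)C
F9 | step 7 | (2R,3R)-3-[3,5-bis(triisopropylsilyloxy)phenoxy]-2-(tert-butyldimethylsilyloxy)-3-[3,5-bis(3-methylbut-2-enyl)-4-(triisopropylsilyloxy)phenyl]propanal | CC(C)=CCc1cc([C@@H](Oc2cc(O[Si](C(C)C)(C(C)C)C(C)C)cc(O[Si](C(C)C)(C(C)C)C(C)C)c2)[C@@H](O[Si](C)(C)C(C)(C)C)C=O)cc(CC=C(C)C)c1O[Si](C(C)C)(C(C)C)C(C)C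
F10 | step 5 | (E)-3-[3,5-bis(3-methylbut-2-enyl)-4-(triisopropylsilyloxy)phenyl]prop-2-en-1-ol | CC(C)=CCc1cc(/C=C/CO)cc(CC=C(C)C)c1O[Si](C(C)C)(C(C)C)C(C)C
F11 | step 1 | 2,6-dibromo-4-iodophenol | Oc1c(Br)cc(I)cc1Br
F12 | step 1 | (2,6-dibromo-4-iodophenoxy)triisopropylsilane | CC(C)[Si](Oc1c(Br)cc(I)cc1Br)(C(C)C)C(C)C
F13 | step 1 | (E)-3-[3,5-dibromo-4-(triisopropylsilyloxy)phenyl]prop-2-enoic acid | OC(=O)/C=C/c1cc(Br)c(O[Si](C(C)C)(C(C)C)C(C)C)c(Br)c1
A1 | alternative 1 | 4-[2,3-trans-4-methoxy-5,7-bis(methoxymethoxy)-3-(4,4,5,5-tetramethyl-1,3,2-dioxaborolan-2-yl)chroman-2-yl]-2,6-bis(3-methylbut-2-enyl)phenol (C2 and C3 as in the target, C4 either way) | CC(C)=CCc1cc([C@H]2Oc3cc(OCOC)cc(OCOC)c3C(OC)[C@@H]2B4OC(C)(C)C(C)(C)O4)cc(CC=C(C)C)c1O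
A2 | alternative 1 | 2-hydroxy-4,6-bis(methoxymethoxy)benzaldehyde | COCOc1cc(O)c(C=O)c(OCOC)c1
A3 | alternative 1 | 4-[(E)-2-(4,4,5,5-tetramethyl-1,3,2-dioxaborolan-2-yl)ethenyl]-2,6-bis(3-methylbut-2-enyl)phenol | CC(C)=CCc1cc(/C=C/B2OC(C)(C)C(C)(C)O2)cc(CC=C(C)C)c1O
A4 | alternative 2 | (2R,3R)-3,5,7-tris(methoxymethoxy)-2-[4-(methoxymethoxy)-3,5-bis(3-methylbut-2-enyl)phenyl]chroman-4-one | CC(C)=CCc1cc([C@H]2Oc3cc(OCOC)cc(OCOC)c3C(=O)[C@@H]2OCOC)cc(CC=C(C)C)c1OCOC
A5 | alternative 2 | methyl (2R,3R)-3-hydroxy-2-(methoxymethoxy)-3-[4-(methoxymethoxy)-3,5-bis(3-methylbut-2-enyl)phenyl]propanoate | CC(C)=CCc1cc([C@@H](O)[C@@H](OCOC)C(=O)OC)cc(CC=C(C)C)c1OCOC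
A6 | alternative 2 | 3,5-bis(methoxymethoxy)-2-(trimethylsilyl)phenyl trifluoromethanesulfonate | COCOc1cc(OCOC)c([Si](C)(C)C)c(OS(=O)(=O)C(F)(F)F)c1
A7 | alternative 3 | (2R,3R)-5,7-bis(methoxymethoxy)-2-[4-(methoxymethoxy)-3,5-bis(3-methylbut-2-enyl)phenyl]-3-(triethylsilyloxy)chroman-4-one | CC(C)=CCc1cc([C@H]2Oc3cc(OCOC)cc(OCOC)c3C(=O)[C@@H]2O[Si](CC)(CC)CC)cc(CC=C(C)C)c1OCOC
A8 | alternative 3 | 2-[3,5-bis(methoxymethoxy)-2-(triethylsilylcarbonyl)phenoxy]-2-[4-(methoxymethoxy)-3,5-bis(3-methylbut-2-enyl)phenyl]acetaldehyde | CC(C)=CCc1cc(C(C=O)Oc2cc(OCOC)cc(OCOC)c2C(=O)[Si](CC)(CC)CC)cc(CC=C(C)C)c1OCOC
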